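**Retrosynthetic overview**

1. The decanoate is made last, from the Z-configured primary allylic alcohol and decanoyl chloride.
2. The (Z)-γ-hydroxy-enone side chain comes from a 2-alkyl-3-methylfuran (singlet-oxygen opening, then aldehyde reduction). The furan ring fixes the Z geometry and masks the side-chain ketone.
3. The C4 carbinol comes from methyl addition to one carbonyl of a cyclohex-2-ene-1,4-dione, anti to the C5 substituent, which puts OH cis to the side chain.
4. Key bond C5–CH2: the C4 oxygen and the side-chain carbonyl are 1,4-related (dissonant), so two carbonyl α-carbons are joined. The ene-dione dienolate is alkylated by 2-(bromomethyl)-3-methylfuran, a latent (Z)-α-bromo-enone (enolonium, a2 synthon), under chiral-ligand control, which sets C5.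
5. No ring is built: the carbocycle is 5,5-dimethylcyclohex-2-enone (γ-oxidised first), and the furan is bought as its 2-carboxylate and opened at the end.

The enantiomer of ligand L* that gives the (R)-alkylation product is used. L* = N1-[2-(dimethylamino)ethyl]-N1,N2-dimethyl-N2-[1-phenyl-2-(piperidin-1-yl)ethyl]ethane-1,2-diamine (configuration not encoded in the SMILES), CN(C)CCN(C)CCN(C)C(CN1CCCCC1)c1ccccc1, a phenylglycine-derived tetraamine that is recovered unchanged by acid extraction.

**Route**

Step 1
Reactants: 1 methyl 3-methylfuran-2-carboxylate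
Product: 2 (3-methylfuran-2-yl)methanol
Conditions: LiAlH4, Et2O, 0 °C; then H2O
Reagents that add atoms: none
Why: Hydride reduction of the ester with LiAlH4 gives the primary alcohol and leaves the furan ring untouched.

Step 2
Reactants: 2 (3-methylfuran-2-yl)methanol
Product: 3 2-(bromomethyl)-3-methylfuran
Conditions: PBr3 (0.4 equiv), Et2O, −20 to 0 °C; cold solution used at once
Reagents that add atoms: phosphorus tribromide, BrP(Br)Br
Why: The alcohol is activated as its phosphite ester and displaced by bromide (SN2), and the acid-labile furfurylic bromide is kept cold and used without storage.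

Step 3
Reactants: 4 5,5-dimethylcyclohex-2-en-1-one
Product: 5 5,5-dimethylcyclohex-2-ene-1,4-dione
Conditions: Pd(OH)2/C (5 mol %), t-BuOOH (5 equiv), K2CO3 (0.25 equiv), CH2Cl2, 4 °C
Reagents that add atoms: tert-butyl hydroperoxide, CC(C)(C)OO
Why: Pd(OH)2/C–t-BuOOH γ-oxidation of an enone (allylic C–H oxidation through tert-butylperoxy radicals) turns the only allylic methylene, C4, into a carbonyl and gives an ene-dione that can enolise at C6 only.

Step 4
Reactants: 5 5,5-dimethylcyclohex-2-ene-1,4-dione; 3 2-(bromomethyl)-3-methylfuran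
Product: 7 (6R)-5,5-dimethyl-6-[(3-methylfuran-2-yl)methyl]cyclohex-2-ene-1,4-dione, via lithium dienolate 6 (not isolated)
Conditions: LiN(SiMe3)2 (1.05 equiv), LiBr, L* (1.1 equiv, enantiomer chosen for the 6R configuration of 7), toluene, −78 °C, 5 added slowly; then 3 (1.5 equiv), −78 to −45 °C
Reagents that add atoms: none
Why: Proposed new method: C6 is the only enolisable carbon of 5, so LiN(SiMe3)2 gives a single dienolate, and within a LiBr/tetraamine L* mixed aggregate this enolate is alkylated (SN2) on one face by 3, a latent (Z)-α-bromo-enone (enolonium, a2 synthon), which joins two carbonyl α-carbons and sets C6 as R, the hindered product not being re-enolised at low temperature; closest known reaction type: ligand-controlled enantioselective benzylation of cyclohexanone and tetralone lithium enolates with chiral polyamines (Koga alkylation).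

Step 5
Reactants: 7 (6R)-5,5-dimethyl-6-[(3-methylfuran-2-yl)methyl]cyclohex-2-ene-1,4-dione
Product: 8 (4S,5R)-4-hydroxy-4,6,6-trimethyl-5-[(3-methylfuran-2-yl)methyl]cyclohex-2-en-1-one
Conditions: MeLi (1.3 equiv), CeCl3 (1.4 equiv, dried), THF, −78 °C; then H2O
Reagents that add atoms: methyllithium, [Li]C
Why: Organocerium (Imamoto-type) 1,2-addition is non-basic, so C6 is not epimerised, and it takes the C1 carbonyl rather than the C4 carbonyl next to the quaternary carbon, from the face anti to the pseudo-axial furfuryl group, which sets the carbinol centre as S with OH cis to the side chain.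

Step 6
Reactants: 8 (4S,5R)-4-hydroxy-4,6,6-trimethyl-5-[(3-methylfuran-2-yl)methyl]cyclohex-2-en-1-one
Product: 11 (4S,5R)-4-hydroxy-5-[(3Z)-5-hydroxy-3-methyl-2-oxopent-3-en-1-yl]-4,6,6-trimethylcyclohex-2-en-1-one, via furan endoperoxide 9 (not isolated), via Z-keto-enal 10 (not isolated)
Conditions: O2, visible light, 5,10,15,20-tetraphenylporphyrin (1 mol %), CH2Cl2, −78 °C; Me2S, −78 to −30 °C; then EtOH, NaBH4, −78 °C
Reagents that add atoms: dioxygen, O=O
Why: Singlet oxygen adds [4+2] across C2/C5 of the furan, Me2S reduces the endoperoxide to the cis-ene-dicarbonyl whose Z geometry is fixed by the former ring, and NaBH4 at −78 °C reduces only the aldehyde (1,2-reduction; the ring ketone is hindered and the side-chain ketone rests as the hemiketal of the cis tertiary OH), no stereocentre being touched.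

Step 7
Reactants: 11 (4S,5R)-4-hydroxy-5-[(3Z)-5-hydroxy-3-methyl-2-oxopent-3-en-1-yl]-4,6,6-trimethylcyclohex-2-en-1-one; 12 decanoyl chloride
Product: 13 [(2Z)-5-[(1R,2S)-2-hydroxy-2,6,6-trimethyl-5-oxocyclohex-3-en-1-yl]-3-methyl-4-oxopent-2-en-1-yl] decanoate
Conditions: pyridine (3 equiv), CH2Cl2, −20 to 0 °C; crude 11 used directly
Reagents that add atoms: none
Why: Pyridine-mediated acylation with the acid chloride (Einhorn esterification) takes the only primary hydroxyl, drains the hemiketal equilibrium toward the open form, leaves both tertiary hydroxyls alone and does not isomerise the Z-enone at low temperature.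

**Compound list**

1 | methyl 3-methylfuran-2-carboxylate | COC(=O)c1occc1C | starting material
2 | (3-methylfuran-2-yl)methanol | OCc1occc1C | intermediate
3 | 2-(bromomethyl)-3-methylfuran | BrCc1occc1C | intermediate
4 | 5,5-dimethylcyclohex-2-en-1-one | O=C1C=CCC(C)(C)C1 | starting material
5 | 5,5-dimethylcyclohex-2-ene-1,4-dione | O=C1C=CC(=O)C(C)(C)C1 | intermediate
6 | lithium 3,3-dimethyl-4-oxocyclohexa-1,5-dien-1-olate | [Li+].[O-]C1=CC(C)(C)C(=O)C=C1 | intermediate
7 | (6R)-5,5-dimethyl-6-[(3-methylfuran-2-yl)methyl]cyclohex-2-ene-1,4-dione | Cc1ccoc1C[C@@H]1C(C)(C)C(=O)C=CC1=O | intermediate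
8 | (4S,5R)-4-hydroxy-4,6,6-trimethyl-5-[(3-methylfuran-2-yl)methyl]cyclohex-2-en-1-one | Cc1ccoc1C[C@@H]1C(C)(C)C(=O)C=C[C@]1(C)O | intermediate
9 | (4S,5R)-4-hydroxy-4,6,6-trimethyl-5-[(6-methyl-2,3,7-trioxabicyclo[2.2.1]hept-5-en-1-yl)methyl]cyclohex-2-en-1-one (bridgehead configuration not controlled) | CC1=CC2OOC1(C[C@@H]3C(C)(C)C(=O)C=C[C@]3(C)O)O2 | intermediate
10 | (2Z)-5-[(1R,2S)-2-hydroxy-2,6,6-trimethyl-5-oxocyclohex-3-en-1-yl]-3-methyl-4-oxopent-2-enal | O=C/C=C(/C)C(=O)C[C@@H]1C(C)(C)C(=O)C=C[C@]1(C)O | intermediate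
11 | (4S,5R)-4-hydroxy-5-[(3Z)-5-hydroxy-3-methyl-2-oxopent-3-en-1-yl]-4,6,6-trimethylcyclohex-2-en-1-one | OC/C=C(/C)C(=O)C[C@@H]1C(C)(C)C(=O)C=C[C@]1(C)O | intermediate
12 | decanoyl chloride | CCCCCCCCCC(Cl)=O | starting material
13 | [(2Z)-5-[(1R,2S)-2-hydroxy-2,6,6-trimethyl-5-oxocyclohex-3-en-1-yl]-3-methyl-4-oxopent-2-en-1-yl] decanoate (CNP0241324.1) | CCCCCCCCCC(=O)OC/C=C(/C)C(=O)C[C@@H]1C(C)(C)C(=O)C=C[C@]1(C)O | target

**Step count and risks**

Total step count: 7. Longest linear sequence: 6 (1 → 2 → 3 → 7 → 8 → 11 → 13; steps 1, 2, 4, 5, 6, 7).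

Step 4 is the most likely to fail: the enantioselectivity of the ligand-controlled alkylation is untested on this dienolate, and the ene-dione is base-sensitive. The fallback sets out from 5 and comes back at 7. Compound 5 is condensed at its less hindered C1 carbonyl with (2S)-1-amino-2-(methoxymethyl)pyrrolidine (SAMP) to give the SAMP hydrazone F1. F1 is deprotonated with LiN(iPr)2 in THF at −78 °C and the aza-enolate is alkylated with 3 at −100 °C to give the alkylated hydrazone F2 (Enders alkylation; the usual topicity gives R at the new centre, otherwise the enantiomeric auxiliary is used). Cleavage with aqueous oxalic acid/Et2O returns 7 and the auxiliary.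

Step 5 is the second risk: both carbonyls of 7 are α-branched, so methyl addition may not discriminate well enough. The fallback sets out from 5 and comes back at 8. The hindered C4 carbonyl of 5 is reduced while C1 is masked as its enolate (LiN(SiMe3)2, then i-Bu2AlH, THF, −78 °C), giving the hydroxy-enone F3. Its alkoxide-enolate is alkylated with 3 as in step 4 (L* enantiomer selected for the 6R product) to give the alkylated hydroxy-enone F4. MeLi/CeCl3 then meets a single ketone and gives the diol F5, and MnO2 in CH2Cl2 oxidises the secondary allylic alcohol only, which gives 8.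

Step 6 is the third risk: the Z-keto-enal 10 can isomerise, and free 11 can cyclise and lose water to re-form furan 8 on handling. The fallback sets out from 8 and comes back at 13 without isolating 11. Compound 8 is taken through the same photooxygenation and Me2S reduction to 10 in the flask. The aldehyde is then reduced with LiAlH(Ot-Bu)3 at −78 °C to the aluminium alkoxide F6, which is acylated in the same flask with 12 and pyridine to give 13.

Further compounds
F1 | step 4 | 4-{[(2S)-2-(methoxymethyl)pyrrolidin-1-yl]imino}-6,6-dimethylcyclohex-2-en-1-one (C=N geometry not fixed) | CC1(C)CC(=NN2CCC[C@H]2COC)C=CC1=O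
F2 | step 4 | (5R)-4-{[(2S)-2-(methoxymethyl)pyrrolidin-1-yl]imino}-6,6-dimethyl-5-[(3-methylfuran-2-yl)methyl]cyclohex-2-en-1-one | Cc1ccoc1C[C@@H]1C(C)(C)C(=O)C=CC1=NN1CCC[C@H]1COC
F3 | step 5 | 4-hydroxy-5,5-dimethylcyclohex-2-en-1-one (racemic) | O=C1C=CC(O)C(C)(C)C1
F4 | step 5 | (6R)-4-hydroxy-5,5-dimethyl-6-[(3-methylfuran-2-yl)methyl]cyclohex-2-en-1-one (both C4 epimers) | Cc1ccoc1C[C@@H]1C(C)(C)C(O)C=CC1=O
F5 | step 5 | (1S,6R)-1,5,5-trimethyl-6-[(3-methylfuran-2-yl)methyl]cyclohex-2-ene-1,4-diol (both C4 epimers) | Cc1ccoc1C[C@@H]1C(C)(C)C(O)C=C[C@]1(C)O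
F6 | step 6 | lithium tri-tert-butoxy{[(2Z)-5-[(1R,2S)-2-hydroxy-2,6,6-trimethyl-5-oxocyclohex-3-en-1-yl]-3-methyl-4-oxopent-2-en-1-yl]oxy}aluminate | [Li+].CC(C)(C)O[Al-](OC(C)(C)C)(OC(C)(C)C)OC/C=C(/C)C(=O)C[C@@H]1C(C)(C)C(=O)C=C[C@]1(C)O
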